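**Retrosynthetic overview**
1. The target is an all-cis tetra-oxygenated cyclohexene (ring numbering C1(OBz)–C2=C3–C4(OBz)–C5(OH)(CH2OH)–C6(OH), CH2OH on the opposite face). Its only ring is closed last, by ring-closing metathesis (C2=C3) of an unprotected acyclic octa-1,7-diene.
2. C4–C5 bond: chromium-catalysed γ-benzoyloxyallylation of an α,α′-dihydroxy ketone held as a transient cyclic phenylboronate (new method; sets C4 and C5).
3. C6–C1 bond: iridium-catalysed carbinol C–H (transfer-hydrogenative) benzoyloxyallylation of a dihydroxyacetone ketal diol (sets C6 and C1).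
4. Three building blocks: dihydroxyacetone (as its dimethyl ketal) and two acrolein-derived benzoyloxyallyl donors (a gem-dibenzoate and an allylic bromide). The donors carry both benzoates, so no protecting-group steps are needed.

Assumption: (R)-SEGPHOS is taken, by analogy with related carbonyl allylations, to give the (3R,4R) adduct in step 3; if the sense is reversed, (S)-SEGPHOS is used.

**Step 1**
Reactants: 1 1,3-dihydroxyacetone
Product: 2 2,2-dimethoxypropane-1,3-diol
Conditions: HC(OMe)3, TsOH·H2O (cat.), MeOH, rt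
Reagents that add atoms: trimethyl orthoformate, COC(OC)OC; methanol, CO
Why: Acid-catalysed ketalisation with orthoformate as water scavenger masks the ketone and leaves a symmetric primary 1,3-diol.

**Step 2**
Reactants: 3 acrolein
Product: 4 prop-2-ene-1,1-diyl dibenzoate
Conditions: Bz2O, H2SO4 (cat.), CH2Cl2, 0 °C to rt
Reagents that add atoms: benzoic anhydride, O=C(OC(=O)c1ccccc1)c1ccccc1
Why: Acid-catalysed acylal formation (1,1-diacyloxylation of the aldehyde) gives the allyl donor with no by-product.

**Step 3**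
Reactants: 2 2,2-dimethoxypropane-1,3-diol (3 equiv); 4 prop-2-ene-1,1-diyl dibenzoate
Product: 6 (3R,4R)-1,3-dihydroxy-2-oxohex-5-en-4-yl benzoate, via dimethyl ketal 5 (not isolated)
Conditions: [Ir(cod)Cl]2 (2.5 mol %), (R)-SEGPHOS (5 mol %), 4-chloro-3-nitrobenzoic acid (10 mol %), Cs2CO3 (20 mol %), THF, 90 °C; then filter, Amberlyst-15, acetone/H2O, 40 °C
Reagents that add atoms: water, O
Why: Krische-type iridium-catalysed transfer-hydrogenative C–C coupling from the alcohol oxidation level: one CH2OH of 2 is dehydrogenated to a non-enolisable aldehyde, which is allylated by the (E)-σ-(benzoyloxy)allyl iridium through a closed chair transition state. This gives the anti adduct, with the ligand setting both new centres (target C6 and C1, both R); mild acid then hydrolyses the ketal, and excess 2 ends as water-soluble 1.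

**Step 4**
Reactants: 3 acrolein
Product: 7 3-bromoprop-1-en-1-yl benzoate (E/Z mixture)
Conditions: BzBr, ZnCl2 (cat.), CH2Cl2, −20 to 0 °C
Reagents that add atoms: benzoyl bromide, O=C(Br)c1ccccc1
Why: Lewis-acid-catalysed conjugate (1,4-) addition of the acyl bromide across the enal gives the γ-acyloxyallyl bromide with no by-product.

**Step 5**
Reactants: 6 (3R,4R)-1,3-dihydroxy-2-oxohex-5-en-4-yl benzoate; 7 3-bromoprop-1-en-1-yl benzoate
Product: 10 (3S,4R,5R,6R)-4,5-dihydroxy-4-(hydroxymethyl)octa-1,7-diene-3,6-diyl dibenzoate, via cyclic phenylboronate 8 (not isolated), via silylated boronate adduct 9 (not isolated)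
Conditions: PhB(OH)2, MgSO4, THF, rt; then 7, CrCl2 (10 mol %), Mn powder, Me3SiCl, THF, 0 °C to rt; then 1 M HCl/MeOH, aqueous sorbitol wash
Reagents that add atoms: none
Why: Proposed new method: divalent chromium (regenerated by Mn powder) reduces 7 to a γ-(benzoyloxy)allyl trivalent chromium species that adds through its oxygen-bearing γ-carbon to the ketone of the six-membered dioxaborinanone 8; attack along the equatorial trajectory, trans to the C4 side chain, sets the tertiary carbinol (target C5, R), and a Zimmerman–Traxler chair with the (E)-allyl chromium and the more substituted ring arm equatorial sets the benzoate carbon (target C4, S), while Me3SiCl releases chromium for turnover and the neutral medium avoids β-elimination of benzoate; the closest known reactions are the catalytic Nozaki–Hiyama–Kishi allylation and the chromium-, indium- or zinc-mediated acyloxyallylation of aldehydes with 3-halopropenyl esters, not yet shown for ketones or on a boronate-templated substrate.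

**Step 6**
Reactants: 10 (3S,4R,5R,6R)-4,5-dihydroxy-4-(hydroxymethyl)octa-1,7-diene-3,6-diyl dibenzoate
Product: 11 (1R,4S,5R,6R)-5,6-dihydroxy-5-(hydroxymethyl)cyclohex-2-ene-1,4-diyl dibenzoate
Conditions: second-generation Grubbs catalyst (H2IMes)(PCy3)Cl2Ru=CHPh (5 mol %), 1,4-benzoquinone (10 mol %), CH2Cl2 (5 mM), 40 °C
Reagents that add atoms: none
Why: Ring-closing metathesis of the 1,7-diene forms the cyclohexene with loss of ethylene; no stereocentre is touched, and benzoquinone suppresses ruthenium hydride isomerisation.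

**Compound list**
1 | 1,3-dihydroxyacetone | OCC(=O)CO | starting material
2 | 2,2-dimethoxypropane-1,3-diol | COC(CO)(CO)OC | intermediate
3 | acrolein | C=CC=O | starting material
4 | prop-2-ene-1,1-diyl dibenzoate | C=CC(OC(=O)c1ccccc1)OC(=O)c1ccccc1 | intermediate
5 | (3R,4R)-1,3-dihydroxy-2,2-dimethoxyhex-5-en-4-yl benzoate | OCC(OC)(OC)[C@H](O)[C@H](OC(=O)c1ccccc1)C=C | intermediate (not isolated)
6 | (3R,4R)-1,3-dihydroxy-2-oxohex-5-en-4-yl benzoate | OCC(=O)[C@H](O)[C@H](OC(=O)c1ccccc1)C=C | intermediate
7 | 3-bromoprop-1-en-1-yl benzoate (E/Z mixture) | BrCC=COC(=O)c1ccccc1 | intermediate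
8 | (1R)-1-[(4R)-5-oxo-2-phenyl-1,3,2-dioxaborinan-4-yl]prop-2-en-1-yl benzoate | O=C1COB(c2ccccc2)O[C@@H]1[C@H](OC(=O)c1ccccc1)C=C | intermediate (not isolated)
9 | (1R)-1-[(4R,5R)-5-[(1S)-1-(benzoyloxy)prop-2-en-1-yl]-2-phenyl-5-(trimethylsilyloxy)-1,3,2-dioxaborinan-4-yl]prop-2-en-1-yl benzoate | C=C[C@H](OC(=O)c1ccccc1)[C@@]1(O[Si](C)(C)C)COB(c2ccccc2)O[C@@H]1[C@H](OC(=O)c1ccccc1)C=C | intermediate (not isolated)
10 | (3S,4R,5R,6R)-4,5-dihydroxy-4-(hydroxymethyl)octa-1,7-diene-3,6-diyl dibenzoate | O=C(O[C@@H](C=C)[C@@](O)(CO)[C@H](O)[C@H](OC(=O)c1ccccc1)C=C)c1ccccc1 | intermediate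
11 | (1R,4S,5R,6R)-5,6-dihydroxy-5-(hydroxymethyl)cyclohex-2-ene-1,4-diyl dibenzoate (all four ring oxygens cis, CH2OH trans) | O=C(O[C@H]1C=C[C@@H](OC(=O)c2ccccc2)[C@@H](O)[C@]1(O)CO)c1ccccc1 | target

**Total step count:** 6
**Longest linear sequence:** 4 steps (1 → 2 → 6 → 10 → 11; the branch 3 → 4 → 6 → 10 → 11 is equally long).

**Three steps most likely to fail**

Step 5 (the proposed new step). Risks are wrong facial selectivity at the ketone, a (Z)-configured allyl chromium giving the C4 epimer, and reductive loss of an α-oxygen by divalent chromium. The fallback uses known chemistry and sets out from 6. Ketalisation with 1,1-dimethoxycyclohexane and PPTS gives the isolable cyclohexylidene ketal (1R)-1-[(2R)-3-oxo-1,5-dioxaspiro[5.5]undecan-2-yl]prop-2-en-1-yl benzoate F4. A stoichiometric indium Barbier acyloxyallylation with 7 (In powder, THF, rt) then gives the tertiary alcohol adduct F5 under substrate control, and minor diastereomers are removed by chromatography. Aqueous trifluoroacetic acid removes the ketal, and the sequence comes back to the route at 10.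

Step 3. Risks are bis-allylation of the diol, 1,2-benzoyl migration under the basic coupling conditions, and sluggish hydrolysis of the electron-poor ketal. The fallback sets out from 2. Transketalisation in acetone with TsOH gives 2,2-dimethyl-1,3-dioxan-5-one F1. Enantioselective deprotonation with C2-symmetric lithium bis(1-phenylethyl)amide and LiCl at −78 °C (antipode chosen to give the 4R product), then anti-selective aldol addition of the ring (E)-enolate to acrolein 3, gives (4R)-4-[(1R)-1-hydroxyprop-2-en-1-yl]-2,2-dimethyl-1,3-dioxan-5-one F2. Benzoylation with BzCl and pyridine gives (1R)-1-[(4R)-2,2-dimethyl-5-oxo-1,3-dioxan-4-yl]prop-2-en-1-yl benzoate F3. Acetonide hydrolysis with Amberlyst-15 in acetone/water comes back to the route at 6.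

Step 6. Risks are slow initiation at the two allylic-benzoate vinyl groups and ruthenium chelation by the free triol. The fallback sets out from 10. Silylation with Et3SiOTf and 2,6-lutidine gives the tris(triethylsilyl) ether of 10 F6. Ring-closing metathesis of this hydroxyl-free diene with the same ruthenium carbene in toluene at 80 °C gives the tris(triethylsilyl) ether of 11 F7. Desilylation with HF·pyridine comes back to the route at 11.

**Further compounds**
F1 | step 3 | 2,2-dimethyl-1,3-dioxan-5-one | CC1(C)OCC(=O)CO1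
F2 | step 3 | (4R)-4-[(1R)-1-hydroxyprop-2-en-1-yl]-2,2-dimethyl-1,3-dioxan-5-one | CC1(C)OCC(=O)[C@H](O1)[C@H](O)C=C
F3 | step 3 | (1R)-1-[(4R)-2,2-dimethyl-5-oxo-1,3-dioxan-4-yl]prop-2-en-1-yl benzoate | CC1(C)OCC(=O)[C@H](O1)[C@H](OC(=O)c1ccccc1)C=C
F4 | step 5 | (1R)-1-[(2R)-3-oxo-1,5-dioxaspiro[5.5]undecan-2-yl]prop-2-en-1-yl benzoate | O=C1COC2(CCCCC2)O[C@@H]1[C@H](OC(=O)c1ccccc1)C=C
F5 | step 5 | cyclohexylidene ketal of 10 across the primary and secondary hydroxyls (tertiary hydroxyl free) | C=C[C@H](OC(=O)c1ccccc1)[C@@]1(O)COC2(CCCCC2)O[C@@H]1[C@H](OC(=O)c1ccccc1)C=C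
F6 | step 6 | tris(triethylsilyl) ether of 10 | O=C(O[C@@H](C=C)[C@@](O[Si](CC)(CC)CC)(CO[Si](CC)(CC)CC)[C@H](O[Si](CC)(CC)CC)[C@H](OC(=O)c1ccccc1)C=C)c1ccccc1
F7 | step 6 | tris(triethylsilyl) ether of 11 | O=C(O[C@H]1C=C[C@@H](OC(=O)c2ccccc2)[C@@H](O[Si](CC)(CC)CC)[C@]1(O[Si](CC)(CC)CC)CO[Si](CC)(CC)CC)c1ccccc1
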